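**Retrosynthetic overview**

1. Ring A is closed last. C1–C10 and C2–C3 are cut together in a decarboxylative radical–polar crossover [4+2] annulation of but-3-en-2-one onto a ring B carboxylic acid (Giese addition, then aldol); the C2 acetate is the Baeyer–Villiger image of the C2 acetyl group that the annulation leaves.
2. Enabling feature: ring A carries in sequence the quaternary, methyl-bearing C10, C2–O, C3–OH and the quaternary C4 with CH3 and CHO. C3 and the C19 formyl carbon are therefore two arms of one gem-diformyl carbon, C2–C3 is an aldol bond, and C10 is a tertiary radical site unmasked from a C10 carboxylic acid by loss of CO2.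
3. Ring B (C5–C10, C7=C8) comes from an Ireland–Claisen rearrangement of a δ-lactone that bears an exocyclic alkenyl group. This forms C9–C10, relays chirality from C7–O to C9 and leaves the carboxyl group on C10.
4. The lactone comes from a citronellate-derived enal (C7–C9, C11–C17) by asymmetric allylation, methacrylate ring-closing metathesis and Michael addition of methylmalononitrile (C4, C18, C3, C19) trans to the C7 substituent.
5. Order of ring formation: temporary δ-lactone, then ring B, then ring A; C13 comes from (R)-citronellic acid.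

Key step: step 9

Remark: labdane numbering of the target is used for all intermediates (decalin C1–C10, side chain C11–C15, C16 on C13, C17 on C8, C18 methyl and C19 formyl on C4, C20 on C10). C21 is the temporary carboxyl carbon on C10. Compound 9 is listed as one epimer at C10; that centre is erased in step 7.

**Route**

Step 1
Reactants: 1 (R)-citronellic acid
Product: 2 tert-butyl (3R)-3,7-dimethyloct-6-enoate
Conditions: Cl3CC(=NH)OtBu (2 equiv), cyclohexane/CH2Cl2, rt
Reagents that add atoms: tert-butyl 2,2,2-trichloroacetimidate, CC(C)(C)OC(=N)C(Cl)(Cl)Cl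
Why: The acid protonates the imidate and is O-alkylated by the tert-butyl cation (imidate esterification), giving an ester that should survive the later hydride, base and peroxide steps and can be removed without base.

Step 2
Reactants: 2 tert-butyl (3R)-3,7-dimethyloct-6-enoate
Product: 4 tert-butyl (3R,6E)-3,7-dimethyl-8-oxooct-6-enoate, via allylic alcohol 3 (not isolated)
Conditions: SeO2 (cat.), t-BuOOH (2 equiv), CH2Cl2, rt; then MnO2 (excess), CH2Cl2, rt
Reagents that add atoms: selenium dioxide, O=[Se]=O; tert-butyl hydroperoxide, CC(C)(C)OO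
Why: SeO2 allylic oxidation (ene reaction, then [2,3]-sigmatropic shift) should oxidise only the (E)-methyl group of the prenyl terminus, and MnO2 takes the allylic alcohol to the (E)-enal, which fixes C7 and the (E)-C8=C9 geometry.

Step 3
Reactants: 4 tert-butyl (3R,6E)-3,7-dimethyl-8-oxooct-6-enoate
Product: 5 tert-butyl (3R,6E,8R)-8-hydroxy-3,7-dimethylundeca-6,10-dienoate
Conditions: (+)-Ipc2BOMe, CH2=CHCH2MgBr, Et2O, −78 °C to rt; then 4, −78 °C; then NaOH, H2O2
Reagents that add atoms: allylmagnesium bromide, C=CC[Mg]Br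
Why: Allylboration through a closed chair transition state with the diisopinocampheyl groups derived from (−)-α-pinene (the antipode that gives (R)-carbinols from benzaldehyde and enals) should set the (R)-carbinol at C7 under reagent control.

Step 4
Reactants: 5 tert-butyl (3R,6E,8R)-8-hydroxy-3,7-dimethylundeca-6,10-dienoate
Product: 6 tert-butyl (3R,6E,8R)-3,7-dimethyl-8-(2-methylprop-2-enoyloxy)undeca-6,10-dienoate
Conditions: CH2=C(CH3)COCl, Et3N, DMAP (cat.), CH2Cl2, 0 °C
Reagents that add atoms: methacryloyl chloride, CC(=C)C(=O)Cl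
Why: DMAP-catalysed acylation of the secondary allylic alcohol installs C21, C10 and C20 without touching a stereocentre.

Step 5
Reactants: 6 tert-butyl (3R,6E,8R)-3,7-dimethyl-8-(2-methylprop-2-enoyloxy)undeca-6,10-dienoate
Product: 7 tert-butyl (3R,6E)-3-methyl-7-[(2R)-5-methyl-6-oxo-3,6-dihydro-2H-pyran-2-yl]oct-6-enoate
Conditions: second-generation Grubbs catalyst (5 mol %), toluene (5 mM), 80 °C
Reagents that add atoms: none
Why: Ring-closing metathesis between the terminal alkene and the methacrylate closes the six-membered lactone and forms C5=C10, while the hindered trisubstituted C8=C9 alkene should stay out of the metathesis.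

Step 6
Reactants: 7 tert-butyl (3R,6E)-3-methyl-7-[(2R)-5-methyl-6-oxo-3,6-dihydro-2H-pyran-2-yl]oct-6-enoate; 8 methylmalononitrile
Product: 9 tert-butyl (3R,6E)-7-[(2R,4S,5R)-4-(1,1-dicyanoethyl)-5-methyl-6-oxooxan-2-yl]-3-methyloct-6-enoate
Conditions: 8 (3 equiv), K2CO3 (0.3 equiv), 18-crown-6 (0.3 equiv), DMSO, 45 °C
Reagents that add atoms: none
Why: Michael addition of the small, linear dicyano carbanion to the lactone β-carbon (C5) anti to the C7 alkenyl group should give the 4,6-trans lactone under kinetic control, because the adduct enolate is protonated at once by the excess C–H acid and no base strong enough to re-enolise or open the lactone is present.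

Step 7
Reactants: 9 tert-butyl (3R,6E)-7-[(2R,4S,5R)-4-(1,1-dicyanoethyl)-5-methyl-6-oxooxan-2-yl]-3-methyloct-6-enoate
Product: 12 (1R,2R,6R)-2-[(3R)-5-tert-butoxy-3-methyl-5-oxopentyl]-6-(1,1-dicyanoethyl)-1,3-dimethylcyclohex-3-ene-1-carboxylic acid, via silyl ketene acetal 10 (not isolated), via silyl ester 11 (not isolated)
Conditions: TBSOTf (1.5 equiv), Et3N (3 equiv), CH2Cl2, −78 to 0 °C; then toluene, 110 °C; then AcOH, THF, H2O, rt
Reagents that add atoms: none
Why: Ireland–Claisen rearrangement of the lactone silyl ketene acetal, for which soft enolisation avoids a free lactone enolate (and so retro-Michael loss of the dicyano carbanion) and the lactone ring imposes a boat transition state: the new bond forms on the lactone face that carries the alkenyl group and suprafacially on the (E)-alkene, so that chirality passes from C7–O to C9, the trans-placed C5 substituent ends cis to the new C9 chain, C7=C8 appears in ring B, and the quaternary C10 carries the carboxyl group.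

Step 8
Reactants: 12 (1R,2R,6R)-2-[(3R)-5-tert-butoxy-3-methyl-5-oxopentyl]-6-(1,1-dicyanoethyl)-1,3-dimethylcyclohex-3-ene-1-carboxylic acid
Product: 13 (1R,2R,6R)-2-[(3R)-5-tert-butoxy-3-methyl-5-oxopentyl]-1,3-dimethyl-6-(2-methyl-1,3-dioxopropan-2-yl)cyclohex-3-ene-1-carboxylic acid
Conditions: i-Bu2AlH (3.5 equiv), toluene, −78 to −50 °C; then 1 M HCl, 0 °C
Reagents that add atoms: water, O
Why: i-Bu2AlH adds one hydride to each nitrile to give N-aluminio aldimines that are not reduced further and hydrolyse to the gem-dialdehyde, while the aluminium carboxylate and the hindered tert-butyl ester should be spared at low temperature (13 may sit partly as its cyclic lactol).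

Step 9
Reactants: 13 (1R,2R,6R)-2-[(3R)-5-tert-butoxy-3-methyl-5-oxopentyl]-1,3-dimethyl-6-(2-methyl-1,3-dioxopropan-2-yl)cyclohex-3-ene-1-carboxylic acid; 14 but-3-en-2-one
Product: 17 tert-butyl (2S,3S,4S,5S,9R,10S,13R)-2-acetyl-3-hydroxy-19-oxolabd-7-en-15-oate, via tertiary radical 15 (not isolated), via potassium enolate 16 (not isolated)
Conditions: 14 (3 equiv), Ir[dF(CF3)ppy]2(dtbbpy)PF6 (1 mol %), K2HPO4 (1 equiv), degassed dry DMF, blue LEDs, rt
Reagents that add atoms: none
Why: Proposed new method: the excited trivalent iridium photocatalyst oxidises the carboxylate of 13, CO2 is lost, the tertiary C10 radical 15 adds to but-3-en-2-one (Giese addition, C1–C10), and the resulting α-acyl radical is reduced by divalent iridium to the (Z)-enolate 16 (radical–polar crossover), which adds to one formyl group (aldol, C2–C3); the closest known reaction types are the photoredox decarboxylative Giese addition of tertiary acids and radical–polar crossover annulations in which the reduced Giese adduct is trapped by an internal electrophile. Ring A closes in the 6-(enolexo)-exo-trig mode through a chair transition state that leads to the trans-decalin. C10 is set by attack of the enone on the face of the planar radical opposite to the two cis substituents at C9 and C5, which leaves C20 cis to both. C2 and C3 are set together, because a (Z)-enolate whose α-substituent (C1) and aldehyde substituent (C4) lie in the same forming six-membered ring can pass through a potassium-bridged closed transition state only with the acetyl group equatorial and the aldehyde oxygen axial, which gives the 2,3-cis hydroxy ketone. C4 is set by the choice between the two diastereotopic formyl groups: the one that reacts leaves the methyl group equatorial and the spectator formyl group axial, so that the 1,3-diaxial contact with C20 involves the smaller formyl group and not a second methyl group. The step needs oxidation of the tertiary carboxylate only (the side-chain acid is masked as its tert-butyl ester) and ring closure faster than enolate protonation, which the six-membered aldol onto a non-enolisable aldehyde in dry DMF should secure.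

Step 10
Reactants: 17 tert-butyl (2S,3S,4S,5S,9R,10S,13R)-2-acetyl-3-hydroxy-19-oxolabd-7-en-15-oate
Product: 18 tert-butyl (2S,3S,4R,5S,9R,10S,13R)-2-acetyl-3,19-dihydroxylabd-7-en-15-oate
Conditions: NaBH4 (0.35 equiv), EtOH/CH2Cl2, −78 °C
Reagents that add atoms: none
Why: Low-temperature, sub-stoichiometric borohydride reduction discriminates aldehydes from ketones, so the C19 formyl group should be taken to the alcohol (where it cannot undergo oxygen insertion in step 11) while the methyl ketone survives.

Step 11
Reactants: 18 tert-butyl (2S,3S,4R,5S,9R,10S,13R)-2-acetyl-3,19-dihydroxylabd-7-en-15-oate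
Product: 21 tert-butyl (2S,3R,4R,5S,9R,10S,13R)-2-acetoxy-3,19-dihydroxylabd-7-en-15-oate, via ketone disilyl ether 19 (not isolated), via acetate disilyl ether 20 (not isolated)
Conditions: TMSOTf (2.5 equiv), 2,6-lutidine (2.2 equiv), CH2Cl2, −78 °C; then Me3SiOOSiMe3 (3 equiv), −78 to −30 °C; then citric acid, MeOH, 0 °C
Reagents that add atoms: bis(trimethylsilyl) peroxide, C[Si](C)(C)OO[Si](C)(C)C
Why: The two hydroxyl groups are first capped as trimethylsilyl ethers, and the small excess of silyl triflate then activates the silyl peroxide for a Baeyer–Villiger oxidation that does not epoxidise alkenes, in which the secondary C2 migrates in preference to methyl with retention of configuration and turns the equatorial acetyl into the equatorial acetate; acidic methanol removes the silyl ethers, and the tert-butyl ester should not be cleaved by the silyl triflate below −30 °C.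

Step 12
Reactants: 21 tert-butyl (2S,3R,4R,5S,9R,10S,13R)-2-acetoxy-3,19-dihydroxylabd-7-en-15-oate
Product: 22 tert-butyl (2S,3R,4S,5S,9R,10S,13R)-2-acetoxy-3-hydroxy-19-oxolabd-7-en-15-oate
Conditions: TEMPO (0.2 equiv), PhI(OAc)2 (1.2 equiv), CH2Cl2, rt
Reagents that add atoms: none
Why: Oxoammonium (TEMPO) oxidation is selective for the primary C19 alcohol over the hindered axial secondary C3 alcohol and stops at the aldehyde under neutral conditions that should not move the acetate.

Step 13
Reactants: 22 tert-butyl (2S,3R,4S,5S,9R,10S,13R)-2-acetoxy-3-hydroxy-19-oxolabd-7-en-15-oate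
Product: 24 (3R)-5-[(1R,4aS,5S,6R,7S,8aS)-7-acetoxy-5-formyl-6-hydroxy-2,5,8a-trimethyl-1,4,4a,5,6,7,8,8a-octahydronaphthalen-1-yl]-3-methylpentanoic acid (CNP0180877.1), via bis-silylated acid 23 (not isolated)
Conditions: TMSOTf (3 equiv), 2,6-lutidine (4 equiv), CH2Cl2, 0 °C to rt; then aq. citric acid
Reagents that add atoms: none
Why: Silyl triflate-mediated cleavage of the tert-butyl ester (loss of 2-methylpropene) gives the trimethylsilyl ester, with the C3 hydroxyl silylated in passing, and both silyl groups are hydrolysed on work-up, so the acid is freed without base or strong protic acid and the acetate, the β-hydroxy aldehyde and the trisubstituted alkene should survive.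

**Compound list**

1 | (R)-citronellic acid, (3R)-3,7-dimethyloct-6-enoic acid | CC(C)=CCC[C@@H](C)CC(=O)O | starting material
2 | tert-butyl (3R)-3,7-dimethyloct-6-enoate | CC(C)=CCC[C@@H](C)CC(=O)OC(C)(C)C | intermediate
3 | tert-butyl (3R,6E)-8-hydroxy-3,7-dimethyloct-6-enoate | OC/C(C)=C/CC[C@@H](C)CC(=O)OC(C)(C)C | intermediate
4 | tert-butyl (3R,6E)-3,7-dimethyl-8-oxooct-6-enoate | O=C/C(C)=C/CC[C@@H](C)CC(=O)OC(C)(C)C | intermediate
5 | tert-butyl (3R,6E,8R)-8-hydroxy-3,7-dimethylundeca-6,10-dienoate | C=CC[C@@H](O)/C(C)=C/CC[C@@H](C)CC(=O)OC(C)(C)C | intermediate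
6 | tert-butyl (3R,6E,8R)-3,7-dimethyl-8-(2-methylprop-2-enoyloxy)undeca-6,10-dienoate | C=CC[C@@H](OC(=O)C(C)=C)/C(C)=C/CC[C@@H](C)CC(=O)OC(C)(C)C | intermediate
7 | tert-butyl (3R,6E)-3-methyl-7-[(2R)-5-methyl-6-oxo-3,6-dihydro-2H-pyran-2-yl]oct-6-enoate | CC1=CC[C@H](/C(C)=C/CC[C@@H](C)CC(=O)OC(C)(C)C)OC1=O | intermediate
8 | methylmalononitrile, 2-methylpropanedinitrile | CC(C#N)C#N | starting material
9 | tert-butyl (3R,6E)-7-[(2R,4S,5R)-4-(1,1-dicyanoethyl)-5-methyl-6-oxooxan-2-yl]-3-methyloct-6-enoate | C[C@@H]1[C@@H](C(C)(C#N)C#N)C[C@H](/C(C)=C/CC[C@@H](C)CC(=O)OC(C)(C)C)OC1=O | intermediate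
10 | tert-butyldimethylsilyl ketene acetal of lactone 9 | CC1=C(O[Si](C)(C)C(C)(C)C)O[C@@H](/C(C)=C/CC[C@@H](C)CC(=O)OC(C)(C)C)C[C@@H]1C(C)(C#N)C#N | intermediate
11 | tert-butyldimethylsilyl ester of acid 12 | CC(C)(C)[Si](C)(C)OC(=O)[C@]1(C)[C@H](CC[C@@H](C)CC(=O)OC(C)(C)C)C(C)=CC[C@@H]1C(C)(C#N)C#N | intermediate
12 | (1R,2R,6R)-2-[(3R)-5-tert-butoxy-3-methyl-5-oxopentyl]-6-(1,1-dicyanoethyl)-1,3-dimethylcyclohex-3-ene-1-carboxylic acid | OC(=O)[C@]1(C)[C@H](CC[C@@H](C)CC(=O)OC(C)(C)C)C(C)=CC[C@@H]1C(C)(C#N)C#N | intermediate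
13 | (1R,2R,6R)-2-[(3R)-5-tert-butoxy-3-methyl-5-oxopentyl]-1,3-dimethyl-6-(2-methyl-1,3-dioxopropan-2-yl)cyclohex-3-ene-1-carboxylic acid | OC(=O)[C@]1(C)[C@H](CC[C@@H](C)CC(=O)OC(C)(C)C)C(C)=CC[C@@H]1C(C)(C=O)C=O | intermediate
14 | but-3-en-2-one (methyl vinyl ketone) | CC(=O)C=C | starting material
15 | tertiary C10 radical formed from 13 by loss of CO2 | C[C]1[C@H](CC[C@@H](C)CC(=O)OC(C)(C)C)C(C)=CC[C@@H]1C(C)(C=O)C=O | intermediate
16 | potassium (Z)-enolate of the Giese adduct (3-oxobutyl chain on C10) | C/C([O-])=C/C[C@@]1(C)[C@H](CC[C@@H](C)CC(=O)OC(C)(C)C)C(C)=CC[C@@H]1C(C)(C=O)C=O.[K+] | intermediate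
17 | tert-butyl (2S,3S,4S,5S,9R,10S,13R)-2-acetyl-3-hydroxy-19-oxolabd-7-en-15-oate | CC(=O)[C@H]1C[C@@]2(C)[C@H](CC[C@@H](C)CC(=O)OC(C)(C)C)C(C)=CC[C@@H]2[C@](C)(C=O)[C@H]1O | intermediate
18 | tert-butyl (2S,3S,4R,5S,9R,10S,13R)-2-acetyl-3,19-dihydroxylabd-7-en-15-oate | CC(=O)[C@H]1C[C@@]2(C)[C@H](CC[C@@H](C)CC(=O)OC(C)(C)C)C(C)=CC[C@@H]2[C@](C)(CO)[C@H]1O | intermediate
19 | tert-butyl (2S,3S,4R,5S,9R,10S,13R)-2-acetyl-3,19-bis(trimethylsilyloxy)labd-7-en-15-oate | CC(=O)[C@H]1C[C@@]2(C)[C@H](CC[C@@H](C)CC(=O)OC(C)(C)C)C(C)=CC[C@@H]2[C@](C)(CO[Si](C)(C)C)[C@H]1O[Si](C)(C)C | intermediate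
20 | tert-butyl (2S,3R,4R,5S,9R,10S,13R)-2-acetoxy-3,19-bis(trimethylsilyloxy)labd-7-en-15-oate | CC(=O)O[C@H]1C[C@@]2(C)[C@H](CC[C@@H](C)CC(=O)OC(C)(C)C)C(C)=CC[C@@H]2[C@](C)(CO[Si](C)(C)C)[C@H]1O[Si](C)(C)C | intermediate
21 | tert-butyl (2S,3R,4R,5S,9R,10S,13R)-2-acetoxy-3,19-dihydroxylabd-7-en-15-oate | CC(=O)O[C@H]1C[C@@]2(C)[C@H](CC[C@@H](C)CC(=O)OC(C)(C)C)C(C)=CC[C@@H]2[C@](C)(CO)[C@H]1O | intermediate
22 | tert-butyl (2S,3R,4S,5S,9R,10S,13R)-2-acetoxy-3-hydroxy-19-oxolabd-7-en-15-oate | CC(=O)O[C@H]1C[C@@]2(C)[C@H](CC[C@@H](C)CC(=O)OC(C)(C)C)C(C)=CC[C@@H]2[C@](C)(C=O)[C@H]1O | intermediate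
23 | trimethylsilyl (2S,3R,4S,5S,9R,10S,13R)-2-acetoxy-19-oxo-3-(trimethylsilyloxy)labd-7-en-15-oate | CC(=O)O[C@H]1C[C@@]2(C)[C@H](CC[C@@H](C)CC(=O)O[Si](C)(C)C)C(C)=CC[C@@H]2[C@](C)(C=O)[C@H]1O[Si](C)(C)C | intermediate
24 | (3R)-5-[(1R,4aS,5S,6R,7S,8aS)-7-acetoxy-5-formyl-6-hydroxy-2,5,8a-trimethyl-1,4,4a,5,6,7,8,8a-octahydronaphthalen-1-yl]-3-methylpentanoic acid (CNP0180877.1) | CC(=O)O[C@H]1C[C@@]2(C)[C@H](CC[C@@H](C)CC(=O)O)C(C)=CC[C@@H]2[C@](C)(C=O)[C@H]1O | target

**Summary**

Total step count: 13. Longest linear sequence: 13 steps, from (R)-citronellic acid (8 and 14 are bought).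

The three steps most likely to fail, with one fallback each:

First, step 9 (the step that bears the proposed new method). What may go wrong: the enolate may be protonated before it closes ring A, the aldol may run through an open transition state and give the C3 epimer, the ring closure may choose the wrong formyl group, or the enone may attack the wrong face of the radical. Fallback with known reactions, setting out from 13: the photoredox decarboxylative Giese addition to 14 is run with the same photocatalyst and K2HPO4 in wet DMF, so that the enolate is protonated and the open-chain tert-butyl keto dialdehyde F1 is isolated. Dehydrogenation with IBX (DMSO/toluene, 70 °C), which can only take place on the CH2–CH2 side of the ketone, gives the (E)-enone dialdehyde F2. Ring A is then closed by hydrogen-mediated reductive aldol cyclisation (Rh(cod)2OTf, (4-CF3C6H4)3P, KOAc, H2 at 1 atm, ClCH2CH2Cl, rt). Hydrometalation of the enone gives the (Z)-rhodium enolate, which adds to a formyl group through a closed transition state to give the 2,3-cis hydroxy ketone. This returns to the route at 17.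

Second, step 6. What may go wrong: the carbanion may add too slowly to the α-methyl enoate, the base may open the lactone by elimination, or reversible addition may drift to the 4,6-cis lactone. Fallback, setting out from 8 and 7: 8 is first converted (TBSCl, Et3N, CH2Cl2) into its N-(tert-butyldimethylsilyl) ketene imine F3, a neutral nucleophile. F3 is added to 7 under Lewis-acid activation of the lactone carbonyl (Mukaiyama–Michael addition, Sc(OTf)3 or catalytic TBSOTf, CH2Cl2, −78 °C), where no basic species is present. Hydrolytic work-up of the silylated adduct returns to the route at 9.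

Third, step 11. What may go wrong: oxygen insertion into the methyl ketone may be slow, the silyl triflate may cleave the tert-butyl ester early, or the acetate may migrate to the C3 oxygen during desilylation. Fallback, setting out from 18: buffered mCPBA (NaHCO3, CH2Cl2, rt to 40 °C) is used in excess so that both the Baeyer–Villiger oxidation and epoxidation of C7=C8 take place, giving the 7,8-epoxy acetate F4. The epoxide is then deoxygenated back to the alkene with Zn and NaI in NaOAc-buffered AcOH, which returns to the route at 21.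

Further compounds
F1 | step 9 | tert-butyl (3R)-3-methyl-5-[(1R,5S,6S)-2,6-dimethyl-5-(2-methyl-1,3-dioxopropan-2-yl)-6-(3-oxobutyl)cyclohex-2-en-1-yl]pentanoate | CC(=O)CC[C@@]1(C)[C@H](CC[C@@H](C)CC(=O)OC(C)(C)C)C(C)=CC[C@@H]1C(C)(C=O)C=O
F2 | step 9 | tert-butyl (3R)-3-methyl-5-[(1R,5S,6S)-2,6-dimethyl-5-(2-methyl-1,3-dioxopropan-2-yl)-6-[(1E)-3-oxobut-1-en-1-yl]cyclohex-2-en-1-yl]pentanoate | CC(=O)/C=C/[C@@]1(C)[C@H](CC[C@@H](C)CC(=O)OC(C)(C)C)C(C)=CC[C@@H]1C(C)(C=O)C=O
F3 | step 6 | N-(tert-butyldimethylsilyl) ketene imine of methylmalononitrile | CC(C#N)=C=N[Si](C)(C)C(C)(C)C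
F4 | step 11 | tert-butyl 2α-acetoxy-7α,8α-epoxy-3α,19-dihydroxylabdan-15-oate (epoxide on the face opposite C20, other centres as in 21) | CC(=O)O[C@H]1C[C@@]2(C)[C@H](CC[C@@H](C)CC(=O)OC(C)(C)C)[C@@]3(C)O[C@H]3C[C@@H]2[C@](C)(CO)[C@H]1O
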